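**Retrosynthetic overview**
- The target is opened to 5,8-dihydroxy-7-methoxy-2',4',5'-trimethoxyisoflavone. The 6-prenyl group is added last (5-O-allyl ether, aromatic Claisen, cross-metathesis) because it would not survive the oxidative step.
- The pyranone ring (ring C, the only ring made) comes from acid cyclisation of a 1,2-diaryl-3,3-dimethoxypropan-1-one, itself made by oxidative 1,2-aryl shift of a chalcone.
- The chalcone comes from a Claisen–Schmidt aldol condensation of the A-ring acetophenone with 2,4,5-trimethoxybenzaldehyde. This key C–C bond becomes C2–C3 of the isoflavone.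
- The acetophenone comes from MOM-directed ortho-lithiation/acetylation of 3,5-dimethoxycatechol bis-MOM ether, made by Dakin oxidation of commercial 2-hydroxy-4,6-dimethoxybenzaldehyde.
- Rings A and B are bought as aromatics. The 5-OMe is freed by chelation-controlled BCl3 cleavage and the 8-OH is carried as a MOM ether through the prenylation.

Assumption: the target has no stereocentre and no stereogenic double bond, so it is achiral and no enantiocontrol is needed.

**Route**

Step 1
Reactants: 1 2-hydroxy-4,6-dimethoxybenzaldehyde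
Product: 3 3,5-dimethoxybenzene-1,2-diol, via aryl formate 2 (not isolated)
Conditions: 30% H2O2 (1.2 eq), 1 M NaOH (1.1 eq), H2O/THF, 0 °C → rt, N2; then Na2S2O3, 1 M HCl
Reagents that add atoms: hydrogen peroxide, OO
Why: Dakin oxidation, in which hydroperoxide adds to the ortho-hydroxybenzaldehyde, the electron-rich aryl group migrates to oxygen and the formate is hydrolysed in situ to the catechol.

Step 2
Reactants: 3 3,5-dimethoxybenzene-1,2-diol
Product: 4 1,5-dimethoxy-2,3-bis(methoxymethoxy)benzene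
Conditions: NaH (2.4 eq), DMF, 0 °C, Ar; then MOMCl (2.5 eq), 0 °C → rt
Reagents that add atoms: chloromethyl methyl ether (MOMCl), COCCl
Why: Williamson-type O-alkylation of both phenoxides gives the bis-MOM ether, which protects the catechol and supplies the directing group for the next step.

Step 3
Reactants: 4 1,5-dimethoxy-2,3-bis(methoxymethoxy)benzene
Product: 6 1-[4,6-dimethoxy-2,3-bis(methoxymethoxy)phenyl]ethan-1-one, via aryllithium 5 (not isolated)
Conditions: n-BuLi (1.15 eq), THF, 0 °C, 1 h; then MeC(O)N(OMe)Me (1.5 eq), −78 °C → rt; aq NH4Cl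
Reagents that add atoms: N-methoxy-N-methylacetamide, CC(=O)N(C)OC
Why: Directed ortho-metalation, in which OMOM (a much stronger director than OMe) steers lithiation to the CH flanked by OMOM and OMe rather than the CH between two OMe groups, and the Weinreb amide acylates the aryllithium without over-addition.

Step 4
Reactants: 6 1-[4,6-dimethoxy-2,3-bis(methoxymethoxy)phenyl]ethan-1-one; 7 2,4,5-trimethoxybenzaldehyde
Product: 9 (2E)-1-[4,6-dimethoxy-2,3-bis(methoxymethoxy)phenyl]-3-(2,4,5-trimethoxyphenyl)prop-2-en-1-one, via aldol adduct 8 (not isolated)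
Conditions: 50% aq KOH (6 eq), EtOH, rt, 36 h
Reagents that add atoms: none
Why: Claisen–Schmidt crossed aldol condensation, in which only the methyl ketone can enolise and only the aldehyde can accept, and E1cB dehydration gives the conjugated E-enone while the MOM and methyl ethers are inert to base.

Step 5
Reactants: 9 (2E)-1-[4,6-dimethoxy-2,3-bis(methoxymethoxy)phenyl]-3-(2,4,5-trimethoxyphenyl)prop-2-en-1-one
Product: 10 1-[4,6-dimethoxy-2,3-bis(methoxymethoxy)phenyl]-3,3-dimethoxy-2-(2,4,5-trimethoxyphenyl)propan-1-one (racemic)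
Conditions: Tl(NO3)3·3H2O (1.2 eq), MeOH/HC(OMe)3 3:1, rt, 3 h; filter off TlNO3, concentrate, use crude
Reagents that add atoms: methanol, CO
Why: Thallium(III)-mediated oxidative rearrangement, in which oxythallation of the enone is followed by a 1,2-shift of the electron-rich aryl group as Tl(I) leaves and methanol traps the cation as the β-keto acetal; no other alkene is present at this stage.

Step 6
Reactants: 10 1-[4,6-dimethoxy-2,3-bis(methoxymethoxy)phenyl]-3,3-dimethoxy-2-(2,4,5-trimethoxyphenyl)propan-1-one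
Product: 12 8-hydroxy-5,7-dimethoxy-3-(2,4,5-trimethoxyphenyl)-4H-chromen-4-one, via 2-methoxyisoflavanone 11 (not isolated)
Conditions: conc. HCl/MeOH (1:10), reflux, 3 h
Reagents that add atoms: none
Why: Acid-catalysed MOM cleavage and acetal cyclisation–elimination, regiochemically unambiguous because the freed 2'-OH is the only non-methylated oxygen ortho to the ketone.

Step 7
Reactants: 12 8-hydroxy-5,7-dimethoxy-3-(2,4,5-trimethoxyphenyl)-4H-chromen-4-one
Product: 13 5,8-dihydroxy-7-methoxy-3-(2,4,5-trimethoxyphenyl)-4H-chromen-4-one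
Conditions: BCl3 (1 M in CH2Cl2, 3 eq), CH2Cl2, −78 °C → 0 °C, 1.5 h; then ice/1 M HCl
Reagents that add atoms: none
Why: Chelation-controlled Lewis-acid ether cleavage, in which boron bridges C4=O and the peri 5-OMe so only that methyl is removed and the other four methyl ethers stay.

Step 8
Reactants: 13 5,8-dihydroxy-7-methoxy-3-(2,4,5-trimethoxyphenyl)-4H-chromen-4-one
Product: 14 5-hydroxy-7-methoxy-8-(methoxymethoxy)-3-(2,4,5-trimethoxyphenyl)-4H-chromen-4-one
Conditions: MOMCl (1.2 eq), iPr2NEt (1.5 eq), CH2Cl2, 0 °C → rt, Ar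
Reagents that add atoms: chloromethyl methyl ether (MOMCl), COCCl
Why: Selective O-alkylation, since the 5-OH is hydrogen-bonded to C4=O and unreactive with an amine base, so only the 8-OH is protected.

Step 9
Reactants: 14 5-hydroxy-7-methoxy-8-(methoxymethoxy)-3-(2,4,5-trimethoxyphenyl)-4H-chromen-4-one
Product: 15 7-methoxy-8-(methoxymethoxy)-5-(prop-2-en-1-yloxy)-3-(2,4,5-trimethoxyphenyl)-4H-chromen-4-one
Conditions: allyl bromide (3 eq), K2CO3 (3 eq), DMF, 60 °C, 8 h
Reagents that add atoms: allyl bromide, C=CCBr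
Why: Williamson ether synthesis under forcing carbonate/DMF conditions alkylates the chelated 5-OH, the only free hydroxyl.

Step 10
Reactants: 15 7-methoxy-8-(methoxymethoxy)-5-(prop-2-en-1-yloxy)-3-(2,4,5-trimethoxyphenyl)-4H-chromen-4-one
Product: 17 5-hydroxy-7-methoxy-8-(methoxymethoxy)-6-(prop-2-en-1-yl)-3-(2,4,5-trimethoxyphenyl)-4H-chromen-4-one, via dienone 16 (not isolated)
Conditions: PhNEt2, 200 °C, sealed tube, Ar, 3 h
Reagents that add atoms: none
Why: Aromatic Claisen rearrangement, a [3,3] shift to C6 (the only free ortho position, since C4a is quaternary) followed by tautomerisation to the chelated phenol.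

Step 11
Reactants: 17 5-hydroxy-7-methoxy-8-(methoxymethoxy)-6-(prop-2-en-1-yl)-3-(2,4,5-trimethoxyphenyl)-4H-chromen-4-one
Product: 18 5-hydroxy-7-methoxy-8-(methoxymethoxy)-6-(3-methylbut-2-en-1-yl)-3-(2,4,5-trimethoxyphenyl)-4H-chromen-4-one
Conditions: Grubbs II (5 mol%), 2-methylbut-2-ene/CH2Cl2 1:3, 40 °C, sealed tube, 12 h
Reagents that add atoms: 2-methylbut-2-ene, CC=C(C)C
Why: Olefin cross-metathesis of the terminal allyl group with excess 2-methylbut-2-ene gives the prenyl group with loss of propene, and the chromone C2=C3 bond does not take part.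

Step 12
Reactants: 18 5-hydroxy-7-methoxy-8-(methoxymethoxy)-6-(3-methylbut-2-en-1-yl)-3-(2,4,5-trimethoxyphenyl)-4H-chromen-4-one
Product: 19 5,8-dihydroxy-7-methoxy-6-(3-methylbut-2-en-1-yl)-3-(2,4,5-trimethoxyphenyl)-4H-chromen-4-one
Conditions: conc. HCl (5 eq), MeOH, 40 °C, 2 h, Ar
Reagents that add atoms: none
Why: Mild acid-catalysed acetal (MOM) cleavage, tolerated by the prenyl group because its only neighbouring hydroxyl is the weakly nucleophilic chelated 5-OH.

**Compound list**
1 | 2-hydroxy-4,6-dimethoxybenzaldehyde | COc1cc(O)c(C=O)c(OC)c1 | starting material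
2 | 2-hydroxy-4,6-dimethoxyphenyl formate | COc1cc(O)c(OC=O)c(OC)c1 | intermediate
3 | 3,5-dimethoxybenzene-1,2-diol | COc1cc(O)c(O)c(OC)c1 | intermediate
4 | 1,5-dimethoxy-2,3-bis(methoxymethoxy)benzene | COCOc1cc(OC)cc(OC)c1OCOC | intermediate
5 | [4,6-dimethoxy-2,3-bis(methoxymethoxy)phenyl]lithium | [Li]c1c(OCOC)c(OCOC)c(OC)cc1OC | intermediate
6 | 1-[4,6-dimethoxy-2,3-bis(methoxymethoxy)phenyl]ethan-1-one | CC(=O)c1c(OCOC)c(OCOC)c(OC)cc1OC | intermediate
7 | 2,4,5-trimethoxybenzaldehyde | COc1cc(OC)c(C=O)cc1OC | starting material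
8 | 3-hydroxy-1-[4,6-dimethoxy-2,3-bis(methoxymethoxy)phenyl]-3-(2,4,5-trimethoxyphenyl)propan-1-one (racemic) | COCOc1c(OCOC)c(OC)cc(OC)c1C(=O)CC(O)c1cc(OC)c(OC)cc1OC | intermediate
9 | (2E)-1-[4,6-dimethoxy-2,3-bis(methoxymethoxy)phenyl]-3-(2,4,5-trimethoxyphenyl)prop-2-en-1-one | COCOc1c(OCOC)c(OC)cc(OC)c1C(=O)/C=C/c1cc(OC)c(OC)cc1OC | intermediate
10 | 1-[4,6-dimethoxy-2,3-bis(methoxymethoxy)phenyl]-3,3-dimethoxy-2-(2,4,5-trimethoxyphenyl)propan-1-one (racemic) | COCOc1c(OCOC)c(OC)cc(OC)c1C(=O)C(C(OC)OC)c1cc(OC)c(OC)cc1OC | intermediate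
11 | 8-hydroxy-2,5,7-trimethoxy-3-(2,4,5-trimethoxyphenyl)-2,3-dihydro-4H-chromen-4-one (racemic, diastereomer mixture) | COC1Oc2c(O)c(OC)cc(OC)c2C(=O)C1c1cc(OC)c(OC)cc1OC | intermediate
12 | 8-hydroxy-5,7-dimethoxy-3-(2,4,5-trimethoxyphenyl)-4H-chromen-4-one | COc1cc(OC)c(-c2coc3c(O)c(OC)cc(OC)c3c2=O)cc1OC | intermediate
13 | 5,8-dihydroxy-7-methoxy-3-(2,4,5-trimethoxyphenyl)-4H-chromen-4-one | COc1cc(OC)c(-c2coc3c(O)c(OC)cc(O)c3c2=O)cc1OC | intermediate
14 | 5-hydroxy-7-methoxy-8-(methoxymethoxy)-3-(2,4,5-trimethoxyphenyl)-4H-chromen-4-one | COc1cc(OC)c(-c2coc3c(OCOC)c(OC)cc(O)c3c2=O)cc1OC | intermediate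
15 | 7-methoxy-8-(methoxymethoxy)-5-(prop-2-en-1-yloxy)-3-(2,4,5-trimethoxyphenyl)-4H-chromen-4-one | COc1cc(OC)c(-c2coc3c(OCOC)c(OC)cc(OCC=C)c3c2=O)cc1OC | intermediate
16 | 7-methoxy-8-(methoxymethoxy)-6-(prop-2-en-1-yl)-3-(2,4,5-trimethoxyphenyl)-4H-chromene-4,5(6H)-dione (racemic) | C=CCC1C(=O)C2=C(OC=C(c3cc(OC)c(OC)cc3OC)C2=O)C(OCOC)=C1OC | intermediate
17 | 5-hydroxy-7-methoxy-8-(methoxymethoxy)-6-(prop-2-en-1-yl)-3-(2,4,5-trimethoxyphenyl)-4H-chromen-4-one | COc1cc(OC)c(-c2coc3c(OCOC)c(OC)c(CC=C)c(O)c3c2=O)cc1OC | intermediate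
18 | 5-hydroxy-7-methoxy-8-(methoxymethoxy)-6-(3-methylbut-2-en-1-yl)-3-(2,4,5-trimethoxyphenyl)-4H-chromen-4-one | COc1cc(OC)c(-c2coc3c(OCOC)c(OC)c(CC=C(C)C)c(O)c3c2=O)cc1OC | intermediate
19 | 5,8-dihydroxy-7-methoxy-6-(3-methylbut-2-en-1-yl)-3-(2,4,5-trimethoxyphenyl)-4H-chromen-4-one | COc1cc(OC)c(-c2coc3c(O)c(OC)c(CC=C(C)C)c(O)c3c2=O)cc1OC | target

**Step count and risks**

Total steps: 12. Longest linear sequence: 12 steps (1 → 19); compound 7 is bought and enters at step 4.

Most likely to fail: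

Step 3 (lithiation/acetylation). Some lithiation may occur at the CH between the two methoxy groups, and the aryllithium may partly deprotonate the Weinreb amide. The fallback sets out from 3 and replaces metalation by electrophilic substitution. Friedel–Crafts/Fries C-acetylation with Ac2O and BF3·OEt2 at 70 °C is directed ortho to the free phenol through the BF2 chelate and gives 1-(2,3-dihydroxy-4,6-dimethoxyphenyl)ethan-1-one F1. Bis-MOM protection of this with NaH and MOMCl in DMF comes back to the route at 6.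

Step 5 (thallium(III) oxidative rearrangement). Both aryl rings are very electron-rich and may be over-oxidised, and the nitric acid formed may strip MOM groups early. The fallback sets out from 9 and uses an epoxide rearrangement instead of an oxidative aryl shift. Weitz–Scheffer epoxidation (30% H2O2, NaOH, MeOH, 0 °C) gives the racemic trans-epoxide [4,6-dimethoxy-2,3-bis(methoxymethoxy)phenyl][3-(2,4,5-trimethoxyphenyl)oxiran-2-yl]methanone F2. BF3·OEt2 in CH2Cl2 at 0 °C opens it at the benzylic carbon and a 1,2-aroyl shift gives 3-[4,6-dimethoxy-2,3-bis(methoxymethoxy)phenyl]-3-oxo-2-(2,4,5-trimethoxyphenyl)propanal F3. Methanolic HCl at reflux then removes both MOM groups and cyclodehydrates, coming back to the route at 12.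

Step 10 (thermal Claisen at 200 °C). Decomposition, MOM loss or cyclisation of the ortho-allylphenol may lower the yield. The fallback sets out from 14 and installs the prenyl group directly, so that steps 9 to 11 are not needed. O-Prenylation with prenyl bromide and K2CO3 in acetone gives 7-methoxy-8-(methoxymethoxy)-5-[(3-methylbut-2-en-1-yl)oxy]-3-(2,4,5-trimethoxyphenyl)-4H-chromen-4-one F4. Montmorillonite K10 in CH2Cl2 at 0 °C → rt then promotes a [1,3] O→C prenyl shift to C6, the only free ortho position, and the route is rejoined at 18.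

**Further compounds**
F1 | step 3 | 1-(2,3-dihydroxy-4,6-dimethoxyphenyl)ethan-1-one | CC(=O)c1c(O)c(O)c(OC)cc1OC
F2 | step 5 | [4,6-dimethoxy-2,3-bis(methoxymethoxy)phenyl][trans-3-(2,4,5-trimethoxyphenyl)oxiran-2-yl]methanone (racemic, one enantiomer drawn) | COCOc1c(OCOC)c(OC)cc(OC)c1C(=O)[C@@H]1O[C@H]1c1cc(OC)c(OC)cc1OC
F3 | step 5 | 3-[4,6-dimethoxy-2,3-bis(methoxymethoxy)phenyl]-3-oxo-2-(2,4,5-trimethoxyphenyl)propanal (racemic) | COCOc1c(OCOC)c(OC)cc(OC)c1C(=O)C(C=O)c1cc(OC)c(OC)cc1OC
F4 | step 10 | 7-methoxy-8-(methoxymethoxy)-5-[(3-methylbut-2-en-1-yl)oxy]-3-(2,4,5-trimethoxyphenyl)-4H-chromen-4-one | COc1cc(OC)c(-c2coc3c(OCOC)c(OC)cc(OCC=C(C)C)c3c2=O)cc1OC
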